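The constants are made up; the run is a simulation.

The pitfall is to read 94 /M as the whole story for D and forget the clock.

    D + L ⇌ D.L (K1 = 94 /M, k1 = 0.23 /M/s)
    D.L → Q (k2 = 0.099 /s)
    Q ⇌ E (K3 = 13, k3 = 0.011 /s)
    Z ⇌ Q, rate k4*(cs4 - [Q]) while solid is left; crystals form when [Q] > cs4 (cs4 = 3.0 mM, k4 = 0.25 /s)

common to all: time 2.0 min
- Friday's: D 0.042 M; L 2.50 equiv (fed, over 80 s); all else is in the flask from the start; the feed brings no volume worth counting
- Wednesday's: D 0.042 M (fed, over 80 s); L 2.50 equiv; all else is in the flask from the start; the feed brings no volume worth counting
- Sunday's: D 0.042 M; L 2.50 equiv; everything together at the start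
- Monday's: D 0.042 M (in portions, 4, over 80 s); L 2.50 equiv; first portion at the start, last at 80 s

- which flask leads in amount of Q, in percent of the D charged ("all alike" within 1.5 percentage points) (Friday's / Wednesday's / Sunday's / Monday's / all alike)
- how much Q is there at the end, in percent of the D charged: Friday's
- how much Q is there at the end, in percent of the D charged: Wednesday's
- how much Q is there at the end, in percent of the D charged: Sunday's
- how much Q is there at the end, in percent of the D charged: Monday's

I follow one D molecule. Once bound as D.L, it falls back at 0.00245 /s and goes on at 0.099 /s, so going on is faster and nearly all of the bound molecules choose Q over falling back. Meeting L at the start of Sunday's runs at 0.0242 /s, slower than going on, so that is the fork I reckon on.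

Multiplying k1 by the excess of L over D and by the time the two share gives 1.74. This is my contact number (a Damköhler number): the larger it is, the smaller a molecule's chance of staying unmet. For Sunday's, with L falling as it reacts, that chance is 11.3 %.

One number is not enough: Q also leaks to E. While crystals stand, dissolved Q sits near 3.0 mM, so E grows at 1.98 mM/min. That is a toll of 9.43 % of the charge, which I book on every flask alike. Sunday's then gets about 79.2 % Q.

In Friday's, Wednesday's and Monday's the fed partner arrives on average 40.0 s late. The contact number drops to 1.16, the unmet chance rises to 21.5 %, and Q comes to about 69.0 %. So I put Sunday's ahead.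

The forecast also names Sunday's, with 62.5 % for Friday's, 61 % for Wednesday's, 74 % for Sunday's and 59 % for Monday's, holding that “having D and L together at full strength from the start gives the most conversion”. My 79.2 % for Sunday's stands higher than its figure, and my 69.0 % for the fed flasks higher than its figures for them.

The flask gives Sunday's, and the forecast's order and numbers hold:

| Flask | Q | D left | E |
|---|---|---|---|
| Friday's | 62.7 % | 23 % | 9.61 % |
| Wednesday's | 61.1 % | 24 % | 9.48 % |
| Sunday's | 74.6 % | 12 % | 11.3 % |
| Monday's | 58.8 % | 26 % | 10.0 % |

Sunday's holds 12 % D beside my 11.3 %, 11.3 % E beside my 9.43 %, and 2.21 % D.L, which I had booked as nothing; together these close the gap to my Q. Monday's, at contact number 1.16, holds 26 % D beside my 21.5 %. In Monday's, D.L goes on with a half-life of 0.12 min at 1.06 min, far shorter than the run of 2.0 min. At the end of Monday's, D.L stands at 5.30 %.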